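Rings: A = 4-alkyl-2-aryloxyphenol, B = para-phenylene, C = 1,2,3-trisubstituted phenol, D = meta-phenylene. The route rests on the C(sp2)–C(sp3) bond between C3 of ring D and the neighbouring CH2 of the A–D ethano bridge. That CH2 is the terminal carbon of a ring-A styrene and C3(D) has no ortho substituent. One-pot 9-BBN hydroboration/intramolecular B-alkyl Suzuki–Miyaura coupling, a formal anti-Markovnikov hydroarylation, therefore closes the 18-membered ring directly at the final oxidation level. Its precursor is the open A–O–B–CH2CH2–C–O–D chain with vinyl on A and chlorine on D. The chloride stays silent while the same reaction on a ring-B bromide builds the B–C bridge.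

Key step: step 6

Remark: the target SMILES holds no stereocentre or stereo-descriptor, and the 18-membered ring is taken to be conformationally mobile. The compound is therefore treated as achiral and no step has to set configuration.

Step 1
Reactants: 1 isovanillin (3-hydroxy-4-methoxybenzaldehyde); 2 4-bromophenylboronic acid
Product: 3 3-(4-bromophenoxy)-4-methoxybenzaldehyde
Conditions: Cu(OAc)2 (1 equiv), pyridine (5 equiv), 4 Å MS, CH2Cl2, air, rt
Reagents that add atoms: none
Why: Chan–Evans–Lam O-arylation transfers the aryl group of the boronic acid to the ring-A phenoxide on copper at room temperature, where the aldehyde and the C–Br bond needed in step 5 are inert.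

Step 2
Reactants: 3 3-(4-bromophenoxy)-4-methoxybenzaldehyde
Product: 4 2-(4-bromophenoxy)-1-methoxy-4-vinylbenzene (A–B fragment)
Conditions: Ph3PCH3Br, KOt-Bu, THF, 0 °C to rt
Reagents that add atoms: methyltriphenylphosphonium bromide, C[P+](c1ccccc1)(c1ccccc1)c1ccccc1.[Br-]
Why: Wittig methylenation with the non-stabilised ylide should turn the aldehyde into the terminal styrene without touching the aryl bromide or the diaryl ether.

Step 3
Reactants: 5 2-fluoro-3-methoxybenzaldehyde; 6 3-chlorophenol
Product: 7 2-(3-chlorophenoxy)-3-methoxybenzaldehyde
Conditions: K2CO3, DMF, 120 °C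
Reagents that add atoms: none
Why: Nucleophilic aromatic substitution (addition–elimination) works because the ortho-formyl group stabilises the Meisenheimer adduct and fluoride leaves readily, while the unactivated C–Cl bond of the phenoxide partner cannot react.

Step 4
Reactants: 7 2-(3-chlorophenoxy)-3-methoxybenzaldehyde
Product: 8 2-(3-chlorophenoxy)-1-methoxy-3-vinylbenzene (C–D fragment)
Conditions: Ph3PCH3Br, KOt-Bu, THF, 0 °C to rt
Reagents that add atoms: methyltriphenylphosphonium bromide, C[P+](c1ccccc1)(c1ccccc1)c1ccccc1.[Br-]
Why: Wittig methylenation of the hindered but non-enolisable aldehyde should give the ring-C styrene, and the aryl chloride and both ethers are inert to the ylide.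

Step 5
Reactants: 8 2-(3-chlorophenoxy)-1-methoxy-3-vinylbenzene; 4 2-(4-bromophenoxy)-1-methoxy-4-vinylbenzene
Product: 10 open-chain vinyl chloride 2-[4-[2-[2-(3-chlorophenoxy)-3-methoxyphenyl]ethyl]phenoxy]-1-methoxy-4-vinylbenzene, via ring-C alkylborane 9 (not isolated)
Conditions: 8 (1.1 equiv), 9-BBN (1.05 equiv), THF, 0 °C to rt; then 3 M aq K3PO4; then 4, PdCl2(dppf)·CH2Cl2 (5 mol %), THF–DMF, 50 °C
Reagents that add atoms: 9-BBN (9-borabicyclo[3.3.1]nonane), B1C2CCCC1CCC2 (its boron cage is held only in intermediate 9)
Why: In this hydroboration/intermolecular B-alkyl Suzuki–Miyaura coupling, 9-BBN puts boron on the terminal carbon of the ring-C styrene, the aqueous base destroys residual B–H before 4 is added, and PdCl2(dppf) at 50 °C should insert only into the ring-B C–Br bond, sparing the ring-D C–Cl bond and the ring-A vinyl group because transmetalation outruns Heck insertion at this temperature.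

Step 6
Reactants: 10 open-chain vinyl chloride
Product: 12 marchantin C dimethyl ether (macrocycle), via ring-A alkylborane 11 (not isolated)
Conditions: 9-BBN (1.5 equiv), THF, rt; then syringe-pump addition (12 h) to SPhos Pd G3 (10 mol %), K3PO4 (3 equiv), THF–H2O (10:1), 65 °C, final ca. 1 mM
Reagents that add atoms: 9-BBN (9-borabicyclo[3.3.1]nonane), B1C2CCCC1CCC2 (its boron cage is held only in intermediate 11)
Why: 9-BBN adds syn and anti-Markovnikov to the ring-A vinyl group, its steric demand placing boron on the terminal CH2, so that this carbon becomes the nucleophilic end of the chain (11). Under aqueous K3PO4 the electron-rich SPhos–Pd(0) inserts into the C3–Cl bond of ring D, the borate transmetalates intramolecularly to a 19-membered aryl(alkyl)palladacycle, and reductive elimination forges the C3(D)–CH2 bond. The closest known reaction type is the B-alkyl Suzuki–Miyaura macrocyclisation used for cyclophanes and macrocyclic natural products, combined with the established coupling of B-alkyl-9-BBN reagents with unactivated aryl chlorides under dialkylbiarylphosphine ligation. One ring is closed, the 18-membered macrocycle (shortest path through the four arenes), by end-to-end closure of the open chain, and no stereocentre is created. The step needs ring closure over oligomerisation, secured by pseudo-high dilution and by the ortho hinge at ring C, the meta hinges at rings A and D and the two bent diaryl ether oxygens that fold the chain ends toward each other; it also needs reductive elimination over β-hydride elimination, secured by the bulky ligand and the unhindered C3 of ring D. Chemoselectivity should pose no problem because the C–B and C–Cl bonds are the only reactive sites left in 11.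

Step 7
Reactants: 12 marchantin C dimethyl ether
Product: 13 marchantin C
Conditions: BBr3 (6 equiv), CH2Cl2, −78 °C to rt; then H2O
Reagents that add atoms: none
Why: In this Lewis-acid aryl methyl ether cleavage, BBr3 binds the two methoxy oxygens and bromide attacks the methyl carbons (SN2), whereas the diaryl ether C–O bonds offer no sp3 carbon and should persist.

Compound list
1 | isovanillin (3-hydroxy-4-methoxybenzaldehyde) | COc1ccc(C=O)cc1O | starting material
2 | 4-bromophenylboronic acid | OB(O)c1ccc(Br)cc1 | starting material
3 | 3-(4-bromophenoxy)-4-methoxybenzaldehyde | COc1ccc(C=O)cc1Oc1ccc(Br)cc1 | intermediate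
4 | 2-(4-bromophenoxy)-1-methoxy-4-vinylbenzene | COc1ccc(C=C)cc1Oc1ccc(Br)cc1 | intermediate
5 | 2-fluoro-3-methoxybenzaldehyde | COc1cccc(C=O)c1F | starting material
6 | 3-chlorophenol | Oc1cccc(Cl)c1 | starting material
7 | 2-(3-chlorophenoxy)-3-methoxybenzaldehyde | COc1cccc(C=O)c1Oc1cccc(Cl)c1 | intermediate
8 | 2-(3-chlorophenoxy)-1-methoxy-3-vinylbenzene | COc1cccc(C=C)c1Oc1cccc(Cl)c1 | intermediate
9 | 9-[2-[2-(3-chlorophenoxy)-3-methoxyphenyl]ethyl]-9-borabicyclo[3.3.1]nonane (ring-C alkylborane, not isolated) | COc1cccc(CCB2C3CCCC2CCC3)c1Oc1cccc(Cl)c1 | intermediate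
10 | 2-[4-[2-[2-(3-chlorophenoxy)-3-methoxyphenyl]ethyl]phenoxy]-1-methoxy-4-vinylbenzene (open-chain vinyl chloride) | COc1ccc(C=C)cc1Oc1ccc(CCc2cccc(OC)c2Oc2cccc(Cl)c2)cc1 | intermediate
11 | B-alkyl-9-BBN from hydroboration of the ring-A vinyl group of 10 (ring-A alkylborane, not isolated) | COc1ccc(CCB2C3CCCC2CCC3)cc1Oc1ccc(CCc2cccc(OC)c2Oc2cccc(Cl)c2)cc1 | intermediate
12 | marchantin C dimethyl ether | COc1ccc2cc1Oc1ccc(cc1)CCc1cccc(OC)c1Oc1cccc(c1)CC2 | intermediate
13 | marchantin C | Oc1ccc2cc1Oc1ccc(cc1)CCc1cccc(O)c1Oc1cccc(c1)CC2 | target

Total step count: 7. Longest linear sequence: 5 steps (1, 2, 5, 6, 7 or 3, 4, 5, 6, 7).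

Steps most likely to fail

Step 6. Intermolecular coupling may outrun ring closure and give oligomers. The 2-arylethyl unit may also be lost by β-hydride elimination on palladium or by protodeboronation before transmetalation.
- The fallback sets out from 10 and comes back at 12.
- It closes the same C3(D)–CH2 bond without any organoboron partner, at the alkene oxidation level.
- An intramolecular Mizoroki–Heck reaction of the ring-D chloride with the terminal carbon of the ring-A vinyl group is run with Pd2(dba)3, P(t-Bu)3·HBF4 and Cs2CO3 in dioxane at 110 °C and ca. 1 mM. It should give the macrocyclic (E)-stilbene dimethyl ether F1.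
- Hydrogenation (H2, Pd/C, EtOAc, rt) then saturates the new alkene to 12. Either alkene geometry would converge there.

Step 5. The arylpalladium species formed from 4 may insert into the free vinyl group of a second molecule, or leftover B–H may hydroborate that vinyl group. Either process erodes the orthogonality of the two alkenes.
- The fallback sets out from 3 and 8 and comes back at 10.
- Ring A keeps its alkene masked as the aldehyde.
- Borane 9, made from 8 as before, is coupled with bromo aldehyde 3 (PdCl2(dppf), aq K3PO4, THF–DMF, 50 °C). This should give 3-[4-[2-[2-(3-chlorophenoxy)-3-methoxyphenyl]ethyl]phenoxy]-4-methoxybenzaldehyde F2.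
- Wittig methylenation (Ph3PCH3Br, KOt-Bu, THF) then converts F2 into 10. Step 2 is dropped, so the step count stays the same.

Step 3. Addition of the phenoxide to the C–F carbon, which is flanked on both sides, may be sluggish. At the temperature needed, base-induced degradation of the aldehyde may compete.
- The fallback sets out from 6 and comes back at 7.
- The addition–elimination is replaced by a copper-catalysed Ullmann-type ether coupling of 6 with commercial 2-bromo-3-methoxybenzaldehyde (COc1cccc(C=O)c1Br). Conditions are CuI, N,N-dimethylglycine and Cs2CO3 in dioxane at 90 °C.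
- The aryl chloride should be inert under these conditions.
- No new compound arises on this way (F0).

Further compounds
F1 | step 6 | macrocyclic (E)-stilbene, marchantin C dimethyl ether with CH=CH in the A–D bridge | COc1ccc2cc1Oc1ccc(cc1)CCc1cccc(OC)c1Oc1cccc(c1)/C=C/2
F2 | step 5 | 3-[4-[2-[2-(3-chlorophenoxy)-3-methoxyphenyl]ethyl]phenoxy]-4-methoxybenzaldehyde | COc1ccc(C=O)cc1Oc1ccc(CCc2cccc(OC)c2Oc2cccc(Cl)c2)cc1
F0 | step 3 | none | none
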